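**Strategy.** The stereocentre C-3 of the hept-1-ene chain (the CH on the phloroglucinol A ring) and its C-1=C-2 styryl neighbour on the 4-hydroxyphenyl ring are read together as the deoxygenated Z-enolate of a 1,3-diarylpropan-1-one. C-3 is therefore the β-carbon of the flat "retro-chalcone" 6. A copper-catalysed asymmetric conjugate addition of the 4-arylbutyl Grignard reagent to 6 joins C-3 to C-4 and sets the only stereocentre under ligand control. O-Triflation of the resulting Z-enolate in the same flask stores the E-styrene geometry, which a Pd/formate reduction releases. A-ring iodination, Weinreb acylation to the chalcone and mild global MOM removal complete the route.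

Key step: step 5

Remark: the stereocentre is read as R (A-ring carbon > C-2 > C-4 > H). Chain locants are C-1 (styryl CH on the aryl ring), C-3 (stereocentre) and C-7 (CH2 on the second aryl ring).
Assumption: the simple MOM ethers 5, 7 and 16 are taken as catalogue compounds; each is otherwise one MOMCl/i-Pr2NEt step from the parent phenol.

**Step 1**
Reactants: 1 5-methoxyresorcinol
Product: 2 1-methoxy-3,5-bis(methoxymethoxy)benzene
Conditions: MOMCl, i-Pr2NEt, CH2Cl2, 0 °C → rt
Reagents that add atoms: chloromethyl methyl ether (MOMCl), COCCl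
Why: O-alkylation of both phenols (MOM protection) gives ethers that later direct the ortho-lithiation and should survive hydroxide, Grignard and Pd chemistry.

**Step 2**
Reactants: 2 1-methoxy-3,5-bis(methoxymethoxy)benzene
Product: 4 4-methoxy-2,6-bis(methoxymethoxy)benzaldehyde, via aryllithium 3 (not isolated)
Conditions: n-BuLi, TMEDA, THF, 0 °C; then DMF, 0 °C → rt; H2O
Reagents that add atoms: N,N-dimethylformamide (DMF), CN(C)C=O
Why: Directed ortho-metalation should take place at the C–H flanked by both OMOM groups (cooperative coordination), and the aryllithium is formylated by DMF.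

**Step 3**
Reactants: 4 4-methoxy-2,6-bis(methoxymethoxy)benzaldehyde; 5 1-[4-(methoxymethoxy)phenyl]ethanone
Product: 6 (2E)-3-[4-methoxy-2,6-bis(methoxymethoxy)phenyl]-1-[4-(methoxymethoxy)phenyl]prop-2-en-1-one
Conditions: KOH, EtOH/H2O, rt
Reagents that add atoms: none
Why: Claisen–Schmidt aldol condensation of a non-enolisable aldehyde with an aryl methyl ketone should give the thermodynamic E-enone.

**Step 4**
Reactants: 7 1-bromo-4-(methoxymethoxy)benzene; 8 1,4-dibromobutane
Product: 10 1-(4-bromobutyl)-4-(methoxymethoxy)benzene, via aryl Grignard reagent 9 (not isolated)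
Conditions: Mg, THF, 40 °C; then 8 (3 equiv), Li2CuCl4 (3 mol %), THF, 0 °C → rt
Reagents that add atoms: none
Why: Copper-catalysed sp2–sp3 cross-coupling of an aryl Grignard reagent with a primary alkyl bromide, with excess dibromide to suppress double coupling.

**Step 5**
Reactants: 6 (2E)-3-[4-methoxy-2,6-bis(methoxymethoxy)phenyl]-1-[4-(methoxymethoxy)phenyl]prop-2-en-1-one; 10 1-(4-bromobutyl)-4-(methoxymethoxy)benzene
Product: 13 (1Z,3R)-3-[4-methoxy-2,6-bis(methoxymethoxy)phenyl]-1,7-bis[4-(methoxymethoxy)phenyl]hept-1-en-1-yl trifluoromethanesulfonate, via Grignard reagent 11 (not isolated), via bromomagnesium Z-enolate 12 (not isolated)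
Conditions: 10, Mg, Et2O, rt; added slowly to 6, CuBr·SMe2 (5 mol %), Josiphos (6 mol %), t-BuOMe/CH2Cl2, −78 °C; then N-(5-chloro-2-pyridyl)triflimide, THF, −78 → 0 °C
Reagents that add atoms: N-(5-chloro-2-pyridyl)bis(trifluoromethanesulfonimide), O=S(=O)(N(c1ccc(Cl)cn1)S(=O)(=O)C(F)(F)F)C(F)(F)F
Why: The alkyl Grignard reagent transmetalates to a chiral diphosphine–copper(I) alkyl, which π-binds the s-cis enone, adds oxidatively at C-3 to a Cu(III) σ-enolate and reductively eliminates, forming the C-3–C-4 bond and the bromomagnesium Z-enolate, which is O-sulfonylated with retention of geometry. The closest known reaction type is the Cu/ferrocenyl-diphosphine-catalysed asymmetric conjugate addition of Grignard reagents to acyclic enones with trapping of the enolate as its enol triflate. No ring is closed. The new C-3 stereocentre is under catalyst control: the ligand antipode is chosen so that the alkyl group enters the Re face of C-3 (A ring > C-2 > H), which corresponds to 3R. The step needs facial selectivity and 1,4-regioselectivity free of uncatalysed Grignard addition, secured by slow addition of 11 at −78 °C to the preformed copper complex, and it needs Z-enolate geometry, secured by the s-cis preference of the aryl enone.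

**Step 6**
Reactants: 13 (1Z,3R)-3-[4-methoxy-2,6-bis(methoxymethoxy)phenyl]-1,7-bis[4-(methoxymethoxy)phenyl]hept-1-en-1-yl trifluoromethanesulfonate
Product: 14 2-{(1E,3R)-1,7-bis[4-(methoxymethoxy)phenyl]hept-1-en-3-yl}-5-methoxy-1,3-bis(methoxymethoxy)benzene
Conditions: Pd(OAc)2 (5 mol %), PPh3 (10 mol %), HCO2H, n-Bu3N, DMF, 60 °C
Reagents that add atoms: none
Why: Palladium-catalysed formate reduction of a vinyl triflate (oxidative addition, decarboxylation to Pd–H, reductive elimination) proceeds with retention, so the Z-triflate should give the E-styrene without touching C-3.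

**Step 7**
Reactants: 14 2-{(1E,3R)-1,7-bis[4-(methoxymethoxy)phenyl]hept-1-en-3-yl}-5-methoxy-1,3-bis(methoxymethoxy)benzene
Product: 15 2-{(1E,3R)-1,7-bis[4-(methoxymethoxy)phenyl]hept-1-en-3-yl}-4-iodo-5-methoxy-1,3-bis(methoxymethoxy)benzene
Conditions: NIS (1.0 equiv), MeCN, 0 °C, dark
Reagents that add atoms: N-iodosuccinimide (NIS), O=C1CCC(=O)N1I
Why: Electrophilic aromatic iodination should occur on the trioxygenated A ring, by far the most nucleophilic π-system, whose two free positions are equivalent, so one regioisomer is expected.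

**Step 8**
Reactants: 16 4-(methoxymethoxy)benzaldehyde; 17 diethyl {2-[methoxy(methyl)amino]-2-oxoethyl}phosphonate
Product: 18 (2E)-N-methoxy-3-[4-(methoxymethoxy)phenyl]-N-methylprop-2-enamide
Conditions: NaH, THF, 0 °C → rt
Reagents that add atoms: none
Why: Horner–Wadsworth–Emmons olefination with a stabilised phosphonate anion should give the E-cinnamoyl Weinreb amide.

**Step 9**
Reactants: 15 2-{(1E,3R)-1,7-bis[4-(methoxymethoxy)phenyl]hept-1-en-3-yl}-4-iodo-5-methoxy-1,3-bis(methoxymethoxy)benzene; 18 (2E)-N-methoxy-3-[4-(methoxymethoxy)phenyl]-N-methylprop-2-enamide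
Product: 20 (2E)-1-{3-[(1E,3R)-1,7-bis[4-(methoxymethoxy)phenyl]hept-1-en-3-yl]-6-methoxy-2,4-bis(methoxymethoxy)phenyl}-3-[4-(methoxymethoxy)phenyl]prop-2-en-1-one, via arylmagnesium chloride 19 (not isolated)
Conditions: i-PrMgCl·LiCl, THF, −20 → 0 °C; then 18, 0 °C → rt; aq. NH4Cl
Reagents that add atoms: none
Why: Iodine–magnesium exchange is faster than deprotonation at C-3, and the aryl Grignard reagent should add 1,2 to the Weinreb amide to give a stable chelate that releases the chalcone ketone only on work-up (Weinreb ketone synthesis).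

**Step 10**
Reactants: 20 (2E)-1-{3-[(1E,3R)-1,7-bis[4-(methoxymethoxy)phenyl]hept-1-en-3-yl]-6-methoxy-2,4-bis(methoxymethoxy)phenyl}-3-[4-(methoxymethoxy)phenyl]prop-2-en-1-one
Product: 22 target, via pentakis(trimethylsilyl) ether 21 (not isolated)
Conditions: TMSOTf, 2,2'-bipyridyl, CH2Cl2, 0 °C → rt; then H2O
Reagents that add atoms: none
Why: TMSOTf/2,2'-bipyridyl converts aryl MOM ethers into aryl silyl ethers under buffered, non-protic conditions, and water then frees the five phenols without acid-promoted cyclisation onto the styrene or the enone.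

**Compound list**
1 | 5-methoxyresorcinol | COc1cc(O)cc(O)c1 | starting material
2 | 1-methoxy-3,5-bis(methoxymethoxy)benzene | COCOc1cc(OC)cc(OCOC)c1 | intermediate
3 | [4-methoxy-2,6-bis(methoxymethoxy)phenyl]lithium | COCOc1cc(OC)cc(OCOC)c1[Li] | intermediate
4 | 4-methoxy-2,6-bis(methoxymethoxy)benzaldehyde | COCOc1cc(OC)cc(OCOC)c1C=O | intermediate
5 | 1-[4-(methoxymethoxy)phenyl]ethanone | CC(=O)c1ccc(OCOC)cc1 | starting material
6 | (2E)-3-[4-methoxy-2,6-bis(methoxymethoxy)phenyl]-1-[4-(methoxymethoxy)phenyl]prop-2-en-1-one | COCOc1cc(OC)cc(OCOC)c1/C=C/C(=O)c1ccc(OCOC)cc1 | intermediate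
7 | 1-bromo-4-(methoxymethoxy)benzene | COCOc1ccc(Br)cc1 | starting material
8 | 1,4-dibromobutane | BrCCCCBr | starting material
9 | [4-(methoxymethoxy)phenyl]magnesium bromide | COCOc1ccc([Mg]Br)cc1 | intermediate
10 | 1-(4-bromobutyl)-4-(methoxymethoxy)benzene | COCOc1ccc(CCCCBr)cc1 | intermediate
11 | {4-[4-(methoxymethoxy)phenyl]butyl}magnesium bromide | COCOc1ccc(CCCC[Mg]Br)cc1 | intermediate
12 | bromomagnesium (1Z,3R)-3-[4-methoxy-2,6-bis(methoxymethoxy)phenyl]-1,7-bis[4-(methoxymethoxy)phenyl]hept-1-en-1-olate | COCOc1cc(OC)cc(OCOC)c1[C@@H](/C=C(\O[Mg]Br)c1ccc(OCOC)cc1)CCCCc1ccc(OCOC)cc1 | intermediate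
13 | (1Z,3R)-3-[4-methoxy-2,6-bis(methoxymethoxy)phenyl]-1,7-bis[4-(methoxymethoxy)phenyl]hept-1-en-1-yl trifluoromethanesulfonate | COCOc1cc(OC)cc(OCOC)c1[C@@H](/C=C(\OS(=O)(=O)C(F)(F)F)c1ccc(OCOC)cc1)CCCCc1ccc(OCOC)cc1 | intermediate
14 | 2-{(1E,3R)-1,7-bis[4-(methoxymethoxy)phenyl]hept-1-en-3-yl}-5-methoxy-1,3-bis(methoxymethoxy)benzene | COCOc1cc(OC)cc(OCOC)c1[C@@H](/C=C/c1ccc(OCOC)cc1)CCCCc1ccc(OCOC)cc1 | intermediate
15 | 2-{(1E,3R)-1,7-bis[4-(methoxymethoxy)phenyl]hept-1-en-3-yl}-4-iodo-5-methoxy-1,3-bis(methoxymethoxy)benzene | COCOc1cc(OC)c(I)c(OCOC)c1[C@@H](/C=C/c1ccc(OCOC)cc1)CCCCc1ccc(OCOC)cc1 | intermediate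
16 | 4-(methoxymethoxy)benzaldehyde | COCOc1ccc(C=O)cc1 | starting material
17 | diethyl {2-[methoxy(methyl)amino]-2-oxoethyl}phosphonate | CCOP(=O)(CC(=O)N(C)OC)OCC | starting material
18 | (2E)-N-methoxy-3-[4-(methoxymethoxy)phenyl]-N-methylprop-2-enamide | COCOc1ccc(/C=C/C(=O)N(C)OC)cc1 | intermediate
19 | {2-[(1E,3R)-1,7-bis[4-(methoxymethoxy)phenyl]hept-1-en-3-yl]-6-methoxy-1,3-bis(methoxymethoxy)phen-4-yl}magnesium chloride (aryl-Mg at the former C–I carbon) | COCOc1cc(OC)c([Mg]Cl)c(OCOC)c1[C@@H](/C=C/c1ccc(OCOC)cc1)CCCCc1ccc(OCOC)cc1 | intermediate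
20 | (2E)-1-{3-[(1E,3R)-1,7-bis[4-(methoxymethoxy)phenyl]hept-1-en-3-yl]-6-methoxy-2,4-bis(methoxymethoxy)phenyl}-3-[4-(methoxymethoxy)phenyl]prop-2-en-1-one | COCOc1cc(OC)c(C(=O)/C=C/c2ccc(OCOC)cc2)c(OCOC)c1[C@@H](/C=C/c1ccc(OCOC)cc1)CCCCc1ccc(OCOC)cc1 | intermediate
21 | pentakis(trimethylsilyl) ether of the target | COc1cc(O[Si](C)(C)C)c([C@@H](/C=C/c2ccc(O[Si](C)(C)C)cc2)CCCCc2ccc(O[Si](C)(C)C)cc2)c(O[Si](C)(C)C)c1C(=O)/C=C/c1ccc(O[Si](C)(C)C)cc1 | intermediate
22 | (2E)-1-{3-[(1E,3R)-1,7-bis(4-hydroxyphenyl)hept-1-en-3-yl]-2,4-dihydroxy-6-methoxyphenyl}-3-(4-hydroxyphenyl)prop-2-en-1-one | COc1cc(O)c([C@@H](/C=C/c2ccc(O)cc2)CCCCc2ccc(O)cc2)c(O)c1C(=O)/C=C/c1ccc(O)cc1 | target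

**Step count.** Total: 10 steps. Longest linear sequence: 8 steps (1, 2, 3, 5, 6, 7, 9, 10).

**Steps most likely to fail**

Step 5. The electron-rich, doubly ortho-substituted β-aryl enone may react sluggishly, so that uncatalysed Grignard addition erodes facial and 1,4-selectivity, and O-triflation of the magnesium enolate may be incomplete. The fallback sets out from enone 6 and forms the same C-3–C-4 bond by 1,3-chirality transfer instead of catalyst control. Corey–Bakshi–Shibata reduction (BH3·SMe2, catalyst antipode that gives the R carbinol) should give (1R,2E)-3-[4-methoxy-2,6-bis(methoxymethoxy)phenyl]-1-[4-(methoxymethoxy)phenyl]prop-2-en-1-ol F1. Esterification with picolinic acid (DCC, DMAP, CH2Cl2, 0 °C) gives its pyridine-2-carboxylate F2. Copper-mediated anti-SN2' substitution with Grignard reagent 11 (CuBr·SMe2, THF, −78 °C), directed to the γ-carbon by the chelating picolinate, should transfer the R carbinol configuration to 3R and create the E-styrene directly. The fallback comes back to the route at 14.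

Step 9. The arylmagnesium flanked by two alkoxy groups may add slowly to the cinnamoyl Weinreb amide, leaving time for conjugate addition or protonation of the aryl-metal. The fallback sets out from iodide 15 and builds the chalcone in two stages. After the same exchange to 19, acylation with the small electrophile N-methoxy-N-methylacetamide should give 1-{3-[(1E,3R)-1,7-bis[4-(methoxymethoxy)phenyl]hept-1-en-3-yl]-6-methoxy-2,4-bis(methoxymethoxy)phenyl}ethanone F3. Claisen–Schmidt condensation of this with aldehyde 16 (KOH, EtOH, rt) comes back to the route at 20.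

Step 6. Palladium hydride may re-add to the new styrene and move the double bond toward the A ring, which would erase the C-3 stereocentre, or a geometrically impure enol triflate may carry E/Z erosion into the alkene. The fallback sets out from enone 6 and bromide 10. Step 5 is run without the triflimide and enolate 12 is protonated to (3R)-3-[4-methoxy-2,6-bis(methoxymethoxy)phenyl]-1,7-bis[4-(methoxymethoxy)phenyl]heptan-1-one F4. NaBH4 (MeOH, 0 °C) gives (3R)-3-[4-methoxy-2,6-bis(methoxymethoxy)phenyl]-1,7-bis[4-(methoxymethoxy)phenyl]heptan-1-ol F5 as C-1 epimers, which is of no consequence. Dehydration with Burgess reagent (toluene, 50 °C; syn-elimination toward the only β-hydrogens at C-2) should give the conjugated E-styrene and comes back to the route at 14.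

**Further compounds**
F1 | step 5 | (1R,2E)-3-[4-methoxy-2,6-bis(methoxymethoxy)phenyl]-1-[4-(methoxymethoxy)phenyl]prop-2-en-1-ol | COCOc1cc(OC)cc(OCOC)c1/C=C/[C@@H](O)c1ccc(OCOC)cc1
F2 | step 5 | (1R,2E)-3-[4-methoxy-2,6-bis(methoxymethoxy)phenyl]-1-[4-(methoxymethoxy)phenyl]prop-2-en-1-yl pyridine-2-carboxylate | COCOc1cc(OC)cc(OCOC)c1/C=C/[C@@H](OC(=O)c1ccccn1)c1ccc(OCOC)cc1
F3 | step 9 | 1-{3-[(1E,3R)-1,7-bis[4-(methoxymethoxy)phenyl]hept-1-en-3-yl]-6-methoxy-2,4-bis(methoxymethoxy)phenyl}ethanone | COCOc1cc(OC)c(C(C)=O)c(OCOC)c1[C@@H](/C=C/c1ccc(OCOC)cc1)CCCCc1ccc(OCOC)cc1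
F4 | step 6 | (3R)-3-[4-methoxy-2,6-bis(methoxymethoxy)phenyl]-1,7-bis[4-(methoxymethoxy)phenyl]heptan-1-one | COCOc1cc(OC)cc(OCOC)c1[C@@H](CC(=O)c1ccc(OCOC)cc1)CCCCc1ccc(OCOC)cc1
F5 | step 6 | (3R)-3-[4-methoxy-2,6-bis(methoxymethoxy)phenyl]-1,7-bis[4-(methoxymethoxy)phenyl]heptan-1-ol (C-1 epimers) | COCOc1cc(OC)cc(OCOC)c1[C@@H](CC(O)c1ccc(OCOC)cc1)CCCCc1ccc(OCOC)cc1
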